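**Retrosynthetic overview**
- Cryptomerin A is unmasked last from its tetrabenzyl ether (O5 and O7 of each flavone half); the 4'-methyl ether is carried from the start.
- Ring C of the apigenin half is the last ring formed, by oxidative closure of a 2'-hydroxychalcone; the chalcone comes from aldol condensation of a flavone aldehyde with 2-hydroxy-4,6-bis(benzyloxy)acetophenone.
- The strategy rests on ring A of the acacetin half: O1 (on C8a) and the C4 carbonyl carbon (on C4a) sit on adjacent carbons directly beside the C5 oxygen, the pattern a 3-alkoxyaryne delivers. Ring C of this half (the first ring formed) is therefore cut at C8a–O1, C4a–C4 and O1–C2 into an aryne and 3-(4-methoxyphenyl)propiolic acid.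
- The aryne comes from an ortho-silylaryl triflate made from the symmetric 3,5-bis(benzyloxy)-4-aryloxyphenol (ortho-bromination, O-silylation, retro-Brook shift, triflation); the symmetry allows only one aryne.
- The C6–O–C4''' diaryl ether is made first, by SNAr of 4-bromo-2,6-dimethoxyphenol on 4-fluorobenzaldehyde, followed by methyl-to-benzyl exchange, acetal protection and conversion of C–Br into C–OH; all benzene rings are bought in.

Key step: step 9

Remark: the target has no stereocentre; the only stereogenic carbon on the route (C2 of a flavanone formed in passing in step 13) is racemic and is removed in the same flask.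

**Route**

Step 1
Reactants: 1 4-bromo-2,6-dimethoxyphenol; 2 4-fluorobenzaldehyde
Product: 3 4-(4-bromo-2,6-dimethoxyphenoxy)benzaldehyde
Conditions: K2CO3 (1.5 equiv), DMF, 120 °C
Reagents that add atoms: none
Why: SNAr (addition–elimination) of the 2,6-dimethoxyphenoxide on the para-formyl-activated fluoroarene; both ortho oxygens are capped as methyl ethers, so no neighbouring phenol can be arylated instead or trigger a Smiles aryl shift, and the aryl bromide is inert.

Step 2
Reactants: 3 4-(4-bromo-2,6-dimethoxyphenoxy)benzaldehyde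
Product: 4 4-(4-bromo-2,6-dihydroxyphenoxy)benzaldehyde
Conditions: BBr3 (4 equiv), CH2Cl2, −78 °C to rt; then H2O, 0 °C
Reagents that add atoms: none
Why: Lewis acid ether cleavage (bromide attacks the O-methyl carbon of the borane–ether adduct) should remove both methyl groups, while the diaryl ether and aryl bromide are untouched and the aldehyde, only reversibly engaged by the Lewis acid, is returned on aqueous work-up.

Step 3
Reactants: 4 4-(4-bromo-2,6-dihydroxyphenoxy)benzaldehyde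
Product: 5 4-[2,6-bis(benzyloxy)-4-bromophenoxy]benzaldehyde
Conditions: BnBr (2.3 equiv), K2CO3 (3 equiv), DMF, rt
Reagents that add atoms: benzyl bromide, BrCc1ccccc1
Why: Williamson O-benzylation of the two equivalent phenols at room temperature should be much faster than any O-to-O migration of the only weakly (mono-formyl) activated aryl group.

Step 4
Reactants: 5 4-[2,6-bis(benzyloxy)-4-bromophenoxy]benzaldehyde
Product: 6 2-{4-[2,6-bis(benzyloxy)-4-bromophenoxy]phenyl}-1,3-dioxolane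
Conditions: HOCH2CH2OH (5 equiv), TsOH·H2O (5 mol %), toluene, reflux, Dean–Stark trap
Reagents that add atoms: ethylene glycol, OCCO
Why: Acid-catalysed acetalization with azeotropic removal of water masks the aldehyde against the organolithium reagents of steps 5 and 8, and the benzyl ethers and aryl bromide are inert.

Step 5
Reactants: 6 2-{4-[2,6-bis(benzyloxy)-4-bromophenoxy]phenyl}-1,3-dioxolane
Product: 9 3,5-bis(benzyloxy)-4-[4-(1,3-dioxolan-2-yl)phenoxy]phenol, via aryllithium 7 (not isolated), via lithium aryltrimethoxyborate 8 (not isolated)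
Conditions: n-BuLi (1.1 equiv), THF, −78 °C; B(OMe)3 (1.5 equiv), −78 °C to rt; 30% H2O2, 2 M NaOH, 0 °C to rt; NH4Cl work-up
Reagents that add atoms: hydrogen peroxide, OO
Why: Bromine–lithium exchange, borylation of the aryllithium and oxidation of the C–B bond by alkaline peroxide (1,2-aryl shift from boron to oxygen) is the standard aryl bromide to phenol sequence, and its basic conditions spare the dioxolane and the benzyl ethers.

Step 6
Reactants: 9 3,5-bis(benzyloxy)-4-[4-(1,3-dioxolan-2-yl)phenoxy]phenol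
Product: 10 3,5-bis(benzyloxy)-2-bromo-4-[4-(1,3-dioxolan-2-yl)phenoxy]phenol
Conditions: NBS (1.0 equiv), CH2Cl2, −78 to −20 °C
Reagents that add atoms: N-bromosuccinimide, O=C1CCC(=O)N1Br
Why: Electrophilic aromatic bromination of a strongly activated phenol whose para position is blocked and whose two ortho positions are equivalent by symmetry, so one equivalent of NBS at low temperature should give a single monobromide while the less electron-rich acetal-bearing ring and benzyl rings are left alone.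

Step 7
Reactants: 10 3,5-bis(benzyloxy)-2-bromo-4-[4-(1,3-dioxolan-2-yl)phenoxy]phenol
Product: 11 {3,5-bis(benzyloxy)-2-bromo-4-[4-(1,3-dioxolan-2-yl)phenoxy]phenoxy}trimethylsilane
Conditions: (Me3Si)2NH (1.5 equiv), THF, 65 °C; concentrate in vacuo, use crude
Reagents that add atoms: hexamethyldisilazane, C[Si](C)(C)N[Si](C)(C)C
Why: O-Silylation of the phenol with hexamethyldisilazane gives only ammonia as by-product and places the silyl group for the O-to-C shift of the next step.

Step 8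
Reactants: 11 {3,5-bis(benzyloxy)-2-bromo-4-[4-(1,3-dioxolan-2-yl)phenoxy]phenoxy}trimethylsilane
Product: 14 3,5-bis(benzyloxy)-4-[4-(1,3-dioxolan-2-yl)phenoxy]-2-(trimethylsilyl)phenyl trifluoromethanesulfonate, via ortho-lithioaryl silyl ether 12 (not isolated), via lithium 2-silylphenoxide 13 (not isolated)
Conditions: n-BuLi (1.1 equiv), THF, −78 °C; PhNTf2 (1.2 equiv), −78 °C to rt
Reagents that add atoms: N-phenylbis(trifluoromethanesulfonimide), O=S(=O)(N(c1ccccc1)S(=O)(=O)C(F)(F)F)C(F)(F)F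
Why: Bromine–lithium exchange gives an ortho-lithioaryl silyl ether that undergoes the anionic 1,3 O-to-C silyl shift (retro-Brook rearrangement), and the resulting phenoxide is O-triflated by PhNTf2, a triflating agent mild enough to leave the dioxolane intact.

Step 9
Reactants: 14 3,5-bis(benzyloxy)-4-[4-(1,3-dioxolan-2-yl)phenoxy]-2-(trimethylsilyl)phenyl trifluoromethanesulfonate; 15 3-(4-methoxyphenyl)propiolic acid (1.5 equiv)
Product: 18 5,7-bis(benzyloxy)-6-[4-(1,3-dioxolan-2-yl)phenoxy]-2-(4-methoxyphenyl)-4H-chromen-4-one, via aryne 16 (not isolated), via ortho-hydroxyaryl ynone 17 (not isolated)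
Conditions: CsF (4 equiv), THF, 125 °C, sealed tube
Reagents that add atoms: none
Why: Fluoride strips the silyl group of 14 and triflate departs to give aryne 16, a single aryne because the parent phenol is symmetric; caesium 3-(4-methoxyphenyl)propiolate then adds through oxygen to the aryne carbon remote from the flanking C3 benzyloxy group, so the aryl anion develops next to that oxygen at the future C4a. The anion attacks the neighbouring ester carbonyl and the four-membered adduct opens to the ortho-acylphenoxide of 17 (anionic O-to-C acyl shift, overall insertion of the aryne into the acid C–O bond), which forms C8a–O1 and C4a–C4. The phenoxide closes pyranone ring C by 6-endo-dig oxa-Michael addition to the ynone (O1–C2), and protonation of the allenolate gives the flavone. The closest known reaction type is the CsF-mediated insertion of arynes into the C–O bond of carboxylic acids, which gives ortho-hydroxyaryl ketones and, with arylpropiolic acids, flavones; no stereocentre is created. Regioselectivity rests on the inductively withdrawing benzyloxy group beside the triple bond (the opposite sense would give the 6,8-bis(benzyloxy)-7-aryloxy isomer), acyl transfer must outrun protonation of the aryl anion (aprotic THF, acid held as its caesium salt), and 6-endo closure is favoured over 5-exo aurone formation because only attack at the β-carbon gives a stabilized allenolate.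

Step 10
Reactants: 18 5,7-bis(benzyloxy)-6-[4-(1,3-dioxolan-2-yl)phenoxy]-2-(4-methoxyphenyl)-4H-chromen-4-one
Product: 19 4-{[5,7-bis(benzyloxy)-2-(4-methoxyphenyl)-4-oxo-4H-chromen-6-yl]oxy}benzaldehyde
Conditions: 1 M HCl, THF, rt
Reagents that add atoms: water, O
Why: Acid-catalysed hydrolysis of the dioxolane releases the aldehyde, and the flavone, diaryl ether and benzyl ethers are stable to dilute aqueous acid at room temperature.

Step 11
Reactants: 20 2,4,6-trihydroxyacetophenone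
Product: 21 1-[2,4-bis(benzyloxy)-6-hydroxyphenyl]ethanone
Conditions: BnBr (2.1 equiv), K2CO3 (2.2 equiv), DMF, rt
Reagents that add atoms: benzyl bromide, BrCc1ccccc1
Why: Williamson benzylation takes the two non-chelated phenols, while the hydroxyl hydrogen-bonded to the acetyl carbonyl is the least nucleophilic and should stay free with two equivalents of benzyl bromide.

Step 12
Reactants: 19 4-{[5,7-bis(benzyloxy)-2-(4-methoxyphenyl)-4-oxo-4H-chromen-6-yl]oxy}benzaldehyde; 21 1-[2,4-bis(benzyloxy)-6-hydroxyphenyl]ethanone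
Product: 22 (E)-1-[2,4-bis(benzyloxy)-6-hydroxyphenyl]-3-(4-{[5,7-bis(benzyloxy)-2-(4-methoxyphenyl)-4-oxo-4H-chromen-6-yl]oxy}phenyl)prop-2-en-1-one
Conditions: KOH (50% aq.), EtOH–THF, rt
Reagents that add atoms: none
Why: Claisen–Schmidt condensation of the acetophenone enolate with the non-enolizable aldehyde followed by E1cB dehydration gives the thermodynamically preferred E-enone, and room temperature is chosen so that hydroxide does not open the pyranone ring already present.

Step 13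
Reactants: 22 (E)-1-[2,4-bis(benzyloxy)-6-hydroxyphenyl]-3-(4-{[5,7-bis(benzyloxy)-2-(4-methoxyphenyl)-4-oxo-4H-chromen-6-yl]oxy}phenyl)prop-2-en-1-one
Product: 24 5,7-bis(benzyloxy)-6-{4-[5,7-bis(benzyloxy)-4-oxo-4H-chromen-2-yl]phenoxy}-2-(4-methoxyphenyl)-4H-chromen-4-one, via flavanone 23 (not isolated)
Conditions: I2 (10 mol %), DMSO, 130 °C
Reagents that add atoms: none
Why: Iodine-catalysed oxidative cyclization of a 2'-hydroxychalcone (6-endo-trig oxa-Michael closure to the flavanone, α-iodination and loss of HI, which DMSO reoxidizes to iodine) forms ring C of the apigenin half and removes the transient C2 stereocentre.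

Step 14
Reactants: 24 5,7-bis(benzyloxy)-6-{4-[5,7-bis(benzyloxy)-4-oxo-4H-chromen-2-yl]phenoxy}-2-(4-methoxyphenyl)-4H-chromen-4-one
Product: 25 cryptomerin A
Conditions: BCl3 (12 equiv), C6HMe5 (12 equiv), CH2Cl2, −78 to −20 °C; MeOH quench, aqueous work-up
Reagents that add atoms: none
Why: BCl3 cleaves all four aryl benzyl ethers at low temperature with pentamethylbenzene trapping the benzyl cations (no C-benzylation of the electron-rich rings), while the aryl methyl ether, the diaryl ether and both C2–C3 double bonds are untouched and the low temperature excludes acid-induced Wessely–Moser isomerization of the 6-aryloxyflavone.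

**Compound list**

1 | 4-bromo-2,6-dimethoxyphenol | COc1cc(Br)cc(OC)c1O | starting material
2 | 4-fluorobenzaldehyde | O=Cc1ccc(F)cc1 | starting material
3 | 4-(4-bromo-2,6-dimethoxyphenoxy)benzaldehyde | COc1cc(Br)cc(OC)c1Oc1ccc(C=O)cc1 | intermediate
4 | 4-(4-bromo-2,6-dihydroxyphenoxy)benzaldehyde | O=Cc1ccc(Oc2c(O)cc(Br)cc2O)cc1 | intermediate
5 | 4-[2,6-bis(benzyloxy)-4-bromophenoxy]benzaldehyde | O=Cc1ccc(Oc2c(OCc3ccccc3)cc(Br)cc2OCc2ccccc2)cc1 | intermediate
6 | 2-{4-[2,6-bis(benzyloxy)-4-bromophenoxy]phenyl}-1,3-dioxolane | Brc1cc(OCc2ccccc2)c(Oc2ccc(C3OCCO3)cc2)c(OCc2ccccc2)c1 | intermediate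
7 | {3,5-bis(benzyloxy)-4-[4-(1,3-dioxolan-2-yl)phenoxy]phenyl}lithium (not isolated) | [Li]c1cc(OCc2ccccc2)c(Oc2ccc(C3OCCO3)cc2)c(OCc2ccccc2)c1 | intermediate
8 | lithium {3,5-bis(benzyloxy)-4-[4-(1,3-dioxolan-2-yl)phenoxy]phenyl}trimethoxyborate (not isolated) | [Li+].CO[B-](OC)(OC)c1cc(OCc2ccccc2)c(Oc2ccc(C3OCCO3)cc2)c(OCc2ccccc2)c1 | intermediate
9 | 3,5-bis(benzyloxy)-4-[4-(1,3-dioxolan-2-yl)phenoxy]phenol | Oc1cc(OCc2ccccc2)c(Oc2ccc(C3OCCO3)cc2)c(OCc2ccccc2)c1 | intermediate
10 | 3,5-bis(benzyloxy)-2-bromo-4-[4-(1,3-dioxolan-2-yl)phenoxy]phenol | Oc1cc(OCc2ccccc2)c(Oc2ccc(C3OCCO3)cc2)c(OCc2ccccc2)c1Br | intermediate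
11 | {3,5-bis(benzyloxy)-2-bromo-4-[4-(1,3-dioxolan-2-yl)phenoxy]phenoxy}trimethylsilane | C[Si](C)(C)Oc1cc(OCc2ccccc2)c(Oc2ccc(C3OCCO3)cc2)c(OCc2ccccc2)c1Br | intermediate
12 | {2,4-bis(benzyloxy)-3-[4-(1,3-dioxolan-2-yl)phenoxy]-6-[(trimethylsilyl)oxy]phenyl}lithium (not isolated) | C[Si](C)(C)Oc1cc(OCc2ccccc2)c(Oc2ccc(C3OCCO3)cc2)c(OCc2ccccc2)c1[Li] | intermediate
13 | lithium 3,5-bis(benzyloxy)-4-[4-(1,3-dioxolan-2-yl)phenoxy]-2-(trimethylsilyl)phenoxide (not isolated) | [Li+].[O-]c1cc(OCc2ccccc2)c(Oc2ccc(C3OCCO3)cc2)c(OCc2ccccc2)c1[Si](C)(C)C | intermediate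
14 | 3,5-bis(benzyloxy)-4-[4-(1,3-dioxolan-2-yl)phenoxy]-2-(trimethylsilyl)phenyl trifluoromethanesulfonate | C[Si](C)(C)c1c(OS(=O)(=O)C(F)(F)F)cc(OCc2ccccc2)c(Oc2ccc(C3OCCO3)cc2)c1OCc1ccccc1 | intermediate
15 | 3-(4-methoxyphenyl)propiolic acid | COc1ccc(C#CC(=O)O)cc1 | starting material
16 | 3,5-bis(benzyloxy)-4-[4-(1,3-dioxolan-2-yl)phenoxy]-1,2-didehydrobenzene (aryne, not isolated) | C1#CC(OCc2ccccc2)=C(Oc2ccc(C3OCCO3)cc2)C(OCc2ccccc2)=C1 | intermediate
17 | 1-{2,4-bis(benzyloxy)-3-[4-(1,3-dioxolan-2-yl)phenoxy]-6-hydroxyphenyl}-3-(4-methoxyphenyl)prop-2-yn-1-one (formed as its caesium phenoxide, not isolated) | COc1ccc(C#CC(=O)c2c(O)cc(OCc3ccccc3)c(Oc3ccc(C4OCCO4)cc3)c2OCc2ccccc2)cc1 | intermediate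
18 | 5,7-bis(benzyloxy)-6-[4-(1,3-dioxolan-2-yl)phenoxy]-2-(4-methoxyphenyl)-4H-chromen-4-one | COc1ccc(-c2cc(=O)c3c(OCc4ccccc4)c(Oc4ccc(C5OCCO5)cc4)c(OCc4ccccc4)cc3o2)cc1 | intermediate
19 | 4-{[5,7-bis(benzyloxy)-2-(4-methoxyphenyl)-4-oxo-4H-chromen-6-yl]oxy}benzaldehyde | COc1ccc(-c2cc(=O)c3c(OCc4ccccc4)c(Oc4ccc(C=O)cc4)c(OCc4ccccc4)cc3o2)cc1 | intermediate
20 | 2,4,6-trihydroxyacetophenone | CC(=O)c1c(O)cc(O)cc1O | starting material
21 | 1-[2,4-bis(benzyloxy)-6-hydroxyphenyl]ethanone | CC(=O)c1c(O)cc(OCc2ccccc2)cc1OCc1ccccc1 | intermediate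
22 | (E)-1-[2,4-bis(benzyloxy)-6-hydroxyphenyl]-3-(4-{[5,7-bis(benzyloxy)-2-(4-methoxyphenyl)-4-oxo-4H-chromen-6-yl]oxy}phenyl)prop-2-en-1-one | COc1ccc(-c2cc(=O)c3c(OCc4ccccc4)c(Oc4ccc(/C=C/C(=O)c5c(O)cc(OCc6ccccc6)cc5OCc5ccccc5)cc4)c(OCc4ccccc4)cc3o2)cc1 | intermediate
23 | 5,7-bis(benzyloxy)-6-{4-[5,7-bis(benzyloxy)-4-oxochroman-2-yl]phenoxy}-2-(4-methoxyphenyl)-4H-chromen-4-one (racemic at C2 of the chromanone, not isolated) | COc1ccc(-c2cc(=O)c3c(OCc4ccccc4)c(Oc4ccc(C5CC(=O)c6c(OCc7ccccc7)cc(OCc7ccccc7)cc6O5)cc4)c(OCc4ccccc4)cc3o2)cc1 | intermediate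
24 | 5,7-bis(benzyloxy)-6-{4-[5,7-bis(benzyloxy)-4-oxo-4H-chromen-2-yl]phenoxy}-2-(4-methoxyphenyl)-4H-chromen-4-one | COc1ccc(-c2cc(=O)c3c(OCc4ccccc4)c(Oc4ccc(-c5cc(=O)c6c(OCc7ccccc7)cc(OCc7ccccc7)cc6o5)cc4)c(OCc4ccccc4)cc3o2)cc1 | intermediate
25 | cryptomerin A, 5,7-dihydroxy-6-[4-(5,7-dihydroxy-4-oxo-4H-chromen-2-yl)phenoxy]-2-(4-methoxyphenyl)-4H-chromen-4-one | COc1ccc(-c2cc(=O)c3c(O)c(Oc4ccc(-c5cc(=O)c6c(O)cc(O)cc6o5)cc4)c(O)cc3o2)cc1 | target

**Step count**

Total: 14 steps. Longest linear sequence: 13 steps (steps 1–10 and 12–14); step 11 is a one-step side branch.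

**Steps most likely to fail**

1. Step 9 (key step). The aryl anion may be protonated before the acyl shift (giving simple O-arylation of the acid), the propiolate may decarboxylate at 125 °C, or addition to the aryne may be misdirected.
Fallback, from 10 back to 19: bromophenol 10 is protected (MOMCl, iPr2NEt, CH2Cl2) as 2-{4-[2,6-bis(benzyloxy)-3-bromo-4-(methoxymethoxy)phenoxy]phenyl}-1,3-dioxolane F1. Acid 15 is converted (MeNHOMe·HCl, EDC·HCl, Et3N, CH2Cl2) into N-methoxy-3-(4-methoxyphenyl)-N-methylprop-2-ynamide F2. Bromine–lithium exchange on F1 (n-BuLi, THF, −78 °C) and acylation of the aryllithium with F2 should give the protected ynone 1-{2,4-bis(benzyloxy)-3-[4-(1,3-dioxolan-2-yl)phenoxy]-6-(methoxymethoxy)phenyl}-3-(4-methoxyphenyl)prop-2-yn-1-one F3. Aqueous HCl in THF/MeOH removes the methoxymethyl group and the dioxolane to give 4-{2,6-bis(benzyloxy)-4-hydroxy-3-[3-(4-methoxyphenyl)prop-2-ynoyl]phenoxy}benzaldehyde F4, which is closed to 19 by amine-mediated 6-endo cyclization (Et2NH, EtOH, reflux). The aryne is avoided altogether and the acyl group is placed by the position of the bromine.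

2. Step 12. Hydroxide may open the pyranone ring of the flavone already present, or the condensation may stall because the aldehyde is poorly soluble.
Fallback, from 19 back to 24: Pinnick oxidation (NaClO2, NaH2PO4, 2-methyl-2-butene, t-BuOH/THF/H2O) gives 4-{[5,7-bis(benzyloxy)-2-(4-methoxyphenyl)-4-oxo-4H-chromen-6-yl]oxy}benzoic acid F5. Esterification with phenol 21 (EDC·HCl, DMAP, CH2Cl2) gives 2-acetyl-3,5-bis(benzyloxy)phenyl 4-{[5,7-bis(benzyloxy)-2-(4-methoxyphenyl)-4-oxo-4H-chromen-6-yl]oxy}benzoate F6. Baker–Venkataraman O-to-C acyl shift with the non-nucleophilic base LiN(SiMe3)2 (THF, −78 °C to rt) gives 1-[2,4-bis(benzyloxy)-6-hydroxyphenyl]-3-(4-{[5,7-bis(benzyloxy)-2-(4-methoxyphenyl)-4-oxo-4H-chromen-6-yl]oxy}phenyl)propane-1,3-dione F7. Cyclodehydration (TsOH·H2O cat., toluene, reflux) gives 24, so steps 12 and 13 are both bypassed.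

3. Step 6. The very electron-rich phenol may be brominated twice (both ortho positions) or oxidized with loss of the para-aryloxy group.
Fallback, from 9 back to 14: carbamoylation (i-PrNCO, Et3N cat., CH2Cl2) gives 3,5-bis(benzyloxy)-4-[4-(1,3-dioxolan-2-yl)phenoxy]phenyl isopropylcarbamate F8. In-situ N-silylation (Me3SiOTf, TMEDA, Et2O), carbamate-directed ortho-lithiation (n-BuLi, TMEDA, −78 °C) at the position also flanked by a benzyloxy group, and quench with Me3SiCl give 3,5-bis(benzyloxy)-4-[4-(1,3-dioxolan-2-yl)phenoxy]-2-(trimethylsilyl)phenyl isopropylcarbamate F9. DBU and Et2NH in MeCN at 40 °C remove the carbamate to give 3,5-bis(benzyloxy)-4-[4-(1,3-dioxolan-2-yl)phenoxy]-2-(trimethylsilyl)phenol F10, which is triflated in the same flask with PhNTf2 to give 14. Steps 6 to 8 are replaced and no halogenation is needed.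

**Further compounds**

F1 | step 9 | 2-{4-[2,6-bis(benzyloxy)-3-bromo-4-(methoxymethoxy)phenoxy]phenyl}-1,3-dioxolane | COCOc1cc(OCc2ccccc2)c(Oc2ccc(C3OCCO3)cc2)c(OCc2ccccc2)c1Br
F2 | step 9 | N-methoxy-3-(4-methoxyphenyl)-N-methylprop-2-ynamide | COc1ccc(C#CC(=O)N(C)OC)cc1
F3 | step 9 | 1-{2,4-bis(benzyloxy)-3-[4-(1,3-dioxolan-2-yl)phenoxy]-6-(methoxymethoxy)phenyl}-3-(4-methoxyphenyl)prop-2-yn-1-one | COCOc1cc(OCc2ccccc2)c(Oc2ccc(C3OCCO3)cc2)c(OCc2ccccc2)c1C(=O)C#Cc1ccc(OC)cc1
F4 | step 9 | 4-{2,6-bis(benzyloxy)-4-hydroxy-3-[3-(4-methoxyphenyl)prop-2-ynoyl]phenoxy}benzaldehyde | COc1ccc(C#CC(=O)c2c(O)cc(OCc3ccccc3)c(Oc3ccc(C=O)cc3)c2OCc2ccccc2)cc1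
F5 | step 12 | 4-{[5,7-bis(benzyloxy)-2-(4-methoxyphenyl)-4-oxo-4H-chromen-6-yl]oxy}benzoic acid | COc1ccc(-c2cc(=O)c3c(OCc4ccccc4)c(Oc4ccc(C(=O)O)cc4)c(OCc4ccccc4)cc3o2)cc1
F6 | step 12 | 2-acetyl-3,5-bis(benzyloxy)phenyl 4-{[5,7-bis(benzyloxy)-2-(4-methoxyphenyl)-4-oxo-4H-chromen-6-yl]oxy}benzoate | COc1ccc(-c2cc(=O)c3c(OCc4ccccc4)c(Oc4ccc(C(=O)Oc5cc(OCc6ccccc6)cc(OCc6ccccc6)c5C(C)=O)cc4)c(OCc4ccccc4)cc3o2)cc1
F7 | step 12 | 1-[2,4-bis(benzyloxy)-6-hydroxyphenyl]-3-(4-{[5,7-bis(benzyloxy)-2-(4-methoxyphenyl)-4-oxo-4H-chromen-6-yl]oxy}phenyl)propane-1,3-dione | COc1ccc(-c2cc(=O)c3c(OCc4ccccc4)c(Oc4ccc(C(=O)CC(=O)c5c(O)cc(OCc6ccccc6)cc5OCc5ccccc5)cc4)c(OCc4ccccc4)cc3o2)cc1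
F8 | step 6 | 3,5-bis(benzyloxy)-4-[4-(1,3-dioxolan-2-yl)phenoxy]phenyl isopropylcarbamate | CC(C)NC(=O)Oc1cc(OCc2ccccc2)c(Oc2ccc(C3OCCO3)cc2)c(OCc2ccccc2)c1
F9 | step 6 | 3,5-bis(benzyloxy)-4-[4-(1,3-dioxolan-2-yl)phenoxy]-2-(trimethylsilyl)phenyl isopropylcarbamate | CC(C)NC(=O)Oc1cc(OCc2ccccc2)c(Oc2ccc(C3OCCO3)cc2)c(OCc2ccccc2)c1[Si](C)(C)C
F10 | step 6 | 3,5-bis(benzyloxy)-4-[4-(1,3-dioxolan-2-yl)phenoxy]-2-(trimethylsilyl)phenol | Oc1cc(OCc2ccccc2)c(Oc2ccc(C3OCCO3)cc2)c(OCc2ccccc2)c1[Si](C)(C)C
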